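## Retrosynthetic overview

1. Presumed biogenesis: a fatty-acyl-primed poly-β-keto thioester closes by Claisen condensation to a 2-acylcyclohexane-1,3-dione, the ring enol attacks the side-chain ketone to give the γ-pyrone, and a ketoreduction at C5 finishes. The synthesis makes the same bonds in the same order.
2. 9 ⇐ 8: asymmetric transfer hydrogenation of the C5 ketone sets the only stereocentre (S).
3. 8 ⇐ 7 ⇐ 6, in one flask: carbocycle first (Claisen closure C4a–C5 of the open-chain triketo ester 6), pyrone second (cyclodehydration of 7).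
4. 6 ⇐ 4 + 5 (terminal acylation of a β-diketone dianion by dimethyl glutarate, same flask); 4 ⇐ 2 + 3 (γ-alkylation of acetylacetone dianion); 2 ⇐ 1.

Assumption: (Z)-hexadec-11-en-1-ol (a bulk moth-pheromone component), acetylacetone and dimethyl glutarate are bought, and LDA is used as the commercial solution.

## Route

Step 1
Reactants: 1 (Z)-hexadec-11-en-1-ol
Product: 2 (Z)-16-iodohexadec-5-ene
Conditions: I2, PPh3, imidazole, CH2Cl2, 0 °C → rt
Reagents that add atoms: iodine, II
Why: Appel-type iodination, in which iodide displaces the alkoxyphosphonium by SN2 at the primary carbon under neutral conditions that leave the Z-alkene untouched.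

Step 2
Reactants: 2 (Z)-16-iodohexadec-5-ene; 3 acetylacetone
Product: 4 (16Z)-henicos-16-ene-2,4-dione
Conditions: 3 (1.5 equiv), LDA (3.0 equiv), THF, 0 °C; then 2 (1.0 equiv), 0 °C → rt; 1 M HCl
Reagents that add atoms: none
Why: Hauser–Harris γ-alkylation, in which the terminal carbanion of the acetylacetone 1,3-dianion is far more nucleophilic than the internal enolate and displaces the primary iodide (SN2) at the methyl carbon only.

Step 3
Reactants: 4 (16Z)-henicos-16-ene-2,4-dione; 5 dimethyl glutarate
Product: 8 2-[(12Z)-heptadec-12-en-1-yl]-7,8-dihydro-4H-chromene-4,5(6H)-dione, via triketo ester 6 (not isolated), via tetraketone 7 (not isolated)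
Conditions: LDA (3.1 equiv), THF, −78 → 0 °C; 5 (1.5 equiv), −78 °C → rt, then reflux, 3 h; then conc. HCl (pH < 1), 60 °C, 2 h
Reagents that add atoms: none
Why: Proposed new method: the dianion of 4 (kinetic deprotonation at CH3 rather than the chain CH2) is acylated at its methyl terminus by one ester group of 5 (Harris-type terminal Claisen acylation of β-diketone dianions; the third equivalent of base takes up the newly acidic proton) to give 6 as its dianion, whose doubly activated C6 attacks the remaining ester in a 6-exo-trig Claisen (Dieckmann) closure driven by formation of the very acidic cyclic β-triketone 7 (the bond the polyketide synthase closes; closest known reactions are the Claisen cyclisation of 3,5,7-triketo esters to acylphloroglucinols and the double Claisen of methyl ketones with diesters to 2-acyl-1,3-diones), and acid then closes the γ-pyrone by enol attack on the side-chain ketone with loss of water (standard 1,3,5-triketone to 4-pyrone cyclodehydration; either ring carbonyl gives the same product), with no stereocentre formed.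

Step 4
Reactants: 8 2-[(12Z)-heptadec-12-en-1-yl]-7,8-dihydro-4H-chromene-4,5(6H)-dione
Product: 9 (5S)-2-[(12Z)-heptadec-12-en-1-yl]-5-hydroxy-5,6,7,8-tetrahydro-4H-chromen-4-one
Conditions: RuCl[(S,S)-TsDPEN](p-cymene) (2 mol %), HCO2H/Et3N (5:2), CH2Cl2, 30 °C
Reagents that add atoms: none
Why: Noyori–Ikariya asymmetric transfer hydrogenation, in which the C5 ketone is flanked by a π-face (C4a=C8a) and a CH2 like the carbonyl of 1-tetralone, so the (S,S)-catalyst gives the (S)-carbinol by the same CH/π-controlled hydride delivery, while the electron-rich pyrone C4=O and the isolated Z-alkene are not reduced.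

## Compound list

1 | (Z)-hexadec-11-en-1-ol | CCCC/C=C\CCCCCCCCCCO | starting material
2 | (Z)-16-iodohexadec-5-ene [(11Z)-1-iodohexadec-11-ene] | CCCC/C=C\CCCCCCCCCCI | intermediate
3 | acetylacetone (pentane-2,4-dione) | CC(=O)CC(C)=O | starting material
4 | (16Z)-henicos-16-ene-2,4-dione | CCCC/C=C\CCCCCCCCCCCC(=O)CC(C)=O | intermediate
5 | dimethyl glutarate (dimethyl pentanedioate) | COC(=O)CCCC(=O)OC | starting material
6 | methyl (21Z)-5,7,9-trioxohexacos-21-enoate | CCCC/C=C\CCCCCCCCCCCC(=O)CC(=O)CC(=O)CCCC(=O)OC | intermediate
7 | 2-[(15Z)-3-oxoicos-15-enoyl]cyclohexane-1,3-dione | CCCC/C=C\CCCCCCCCCCCC(=O)CC(=O)C1C(=O)CCCC1=O | intermediate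
8 | 2-[(12Z)-heptadec-12-en-1-yl]-7,8-dihydro-4H-chromene-4,5(6H)-dione | CCCC/C=C\CCCCCCCCCCCc1cc(=O)c2c(o1)CCCC2=O | intermediate
9 | (5S)-2-[(12Z)-heptadec-12-en-1-yl]-5-hydroxy-5,6,7,8-tetrahydro-4H-chromen-4-one | CCCC/C=C\CCCCCCCCCCCc1cc(=O)c2c(o1)CCC[C@@H]2O | target

## Step count and fallbacks

Total step count: 4. Longest linear sequence: 4 steps (1 → 2 → 4 → 8 → 9).

The three steps most likely to fail:

**Step 3.** The dianion can be quenched by the acidic product or the base diverted by ester enolisation; a second dianion can attack the free ester; the Claisen ring closure can stall, in which case acid turns uncyclised 6 into a monocyclic pyrone ester. The fallback sets out from iodide 2 and buys the carbocycle instead of making it. The lithium dienolate of commercial 2,2,6-trimethyl-4H-1,3-dioxin-4-one (LDA, THF/DMPU, −78 °C) is alkylated at its 6-methyl group by 2 to give 6-[(12Z)-heptadec-12-en-1-yl]-2,2-dimethyl-4H-1,3-dioxin-4-one F1. Heating F1 in toluene at 110 °C with cyclohexane-1,3-dione expels acetone and gives the acylketene (15Z)-icosa-1,15-diene-1,3-dione F2. The dione captures F2 (DMAP cat.) to give tetraketone 7, and TsOH closes the pyrone. The route is rejoined at 8.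

**Step 4.** The C5 ketone is an electron-rich, vinylogous-ester-like carbonyl with a peri C4=O, so transfer hydrogenation may be slow or poorly selective. The fallback sets out from 8. Luche reduction (NaBH4, CeCl3·7H2O, MeOH, −20 °C) gives racemic 2-[(12Z)-heptadec-12-en-1-yl]-5-hydroxy-5,6,7,8-tetrahydro-4H-chromen-4-one F3. Lipase kinetic resolution (CAL-B, vinyl acetate, MTBE, 30 °C) acetylates the (R)-enantiomer, as predicted by the Kazlauskas rule and as found for 1-tetralol, to (5R)-2-[(12Z)-heptadec-12-en-1-yl]-4-oxo-5,6,7,8-tetrahydro-4H-chromen-5-yl acetate F4. The unreacted (S)-alcohol is separated by chromatography; the maximum yield is 50 %. The route is rejoined at 9.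

**Step 2.** Proton transfer between the product and the dianion can cause dialkylation or incomplete conversion of the long-chain iodide. The fallback sets out from 2 and replaces the dianion by a mono-anion alkylation followed by a separate acylation. Lithiated acetone N,N-dimethylhydrazone (n-BuLi, THF, 0 °C) is alkylated by 2 to give (14Z)-nonadec-14-en-2-one N,N-dimethylhydrazone F5. Hydrolysis (aqueous oxalic acid, Et2O) gives (14Z)-nonadec-14-en-2-one F6. A crossed Claisen condensation of F6 at its methyl group with ethyl acetate (NaH, THF, reflux) gives the β-diketone. The route is rejoined at 4.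

## Further compounds

F1 | step 3 | 6-[(12Z)-heptadec-12-en-1-yl]-2,2-dimethyl-4H-1,3-dioxin-4-one | CCCC/C=C\CCCCCCCCCCCC1=CC(=O)OC(C)(C)O1
F2 | step 3 | (15Z)-icosa-1,15-diene-1,3-dione (acylketene) | CCCC/C=C\CCCCCCCCCCCC(=O)C=C=O
F3 | step 4 | racemic 2-[(12Z)-heptadec-12-en-1-yl]-5-hydroxy-5,6,7,8-tetrahydro-4H-chromen-4-one | CCCC/C=C\CCCCCCCCCCCc1cc(=O)c2c(o1)CCCC2O
F4 | step 4 | (5R)-2-[(12Z)-heptadec-12-en-1-yl]-4-oxo-5,6,7,8-tetrahydro-4H-chromen-5-yl acetate | CCCC/C=C\CCCCCCCCCCCc1cc(=O)c2c(o1)CCC[C@H]2OC(C)=O
F5 | step 2 | (14Z)-nonadec-14-en-2-one N,N-dimethylhydrazone | CCCC/C=C\CCCCCCCCCCCC(C)=NN(C)C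
F6 | step 2 | (14Z)-nonadec-14-en-2-one | CCCC/C=C\CCCCCCCCCCCC(C)=O
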